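**Retrosynthetic overview**
- The route rests on pyranone ring C′ (O1′, C2′, C3′, C4′, C4a′, C8a′) of the 5,7-dihydroxyflavone unit. It lies between the mirror-symmetric phloroglucinol ring A′ and the para-phenylene ring D. Cutting C4a′–C4′, C4′–C3′ and O1′–C2′ gives iodoresorcinol 6, carbon monoxide 19 (as C4′) and arylalkyne 18 (C3′ and C2′).
- Alkyne 18 comes from aldehyde 16 by one-carbon homologation. Aldehyde 16 comes from 6-hydroxyflavone 14 and 4-fluorobenzaldehyde 15 by SNAr, which forms the diaryl ether between C6 and ring D.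
- Ring C of unit 1 comes from 1,3-diketone 13, made from acetophenone 9 (from 2,6-dimethoxyhydroquinone 7) and acid chloride 11.
- Iodoresorcinol 6 comes from phloroglucinol 1 by monobenzylation, bis-MOM protection, lithiation between the acetals, iodination and unmasking.
- Ring order: ring C (step 8), then ring C′ (step 11). The last step removes both benzyl ethers and the chelated 5-methyl ether.

Key step: step 11

Remark on the chemistry: unprimed locants and rings A, B, C belong to the 6-aryloxy-5-hydroxy-7-methoxyflavone (unit 1). Primed locants and rings A′, C′ belong to the 5,7-dihydroxyflavone (unit 2). Ring D is the para-phenylene between the ether oxygen on C6 and C2′. The target has no stereocenter. Compounds 1, 7, 10, 15, 19 and the Ohira–Bestmann reagent are assumed to be purchasable.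

**Route**

Step 1
Reactants: 1 phloroglucinol
Product: 2 5-benzyloxybenzene-1,3-diol
Conditions: BnBr (0.35 equiv), K2CO3, DMF, 0 °C → rt (1 in excess)
Reagents that add atoms: benzyl bromide, BrCc1ccccc1
Why: Williamson etherification of one of three equivalent hydroxyls in a dipolar aprotic solvent, where the phenoxide reacts at oxygen; the excess of triol should keep di- and tri-ethers low, and unreacted 1 is washed out with water.

Step 2
Reactants: 2 5-benzyloxybenzene-1,3-diol
Product: 3 1-benzyloxy-3,5-bis(methoxymethoxy)benzene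
Conditions: MOMCl, i-Pr2NEt, CH2Cl2, 0 °C → rt
Reagents that add atoms: chloromethyl methyl ether, COCCl
Why: O-alkylation of both remaining phenols by the α-chloro ether (acetal protection) is fast under mild amine base and installs the two groups that direct the metalation.

Step 3
Reactants: 3 1-benzyloxy-3,5-bis(methoxymethoxy)benzene
Product: 5 5-benzyloxy-2-iodo-1,3-bis(methoxymethoxy)benzene, via 2-lithio arene 4 (not isolated)
Conditions: n-BuLi, THF, 0 °C; then I2, THF, −78 °C → rt; aq. Na2S2O3
Reagents that add atoms: iodine, II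
Why: Directed ortho-metalation: the hydrogen at C2 sits between two lithium-coordinating MOM ethers and is removed in preference to those next to the benzyl ether, and iodinolysis of the aryllithium fixes iodine at that carbon.

Step 4
Reactants: 5 5-benzyloxy-2-iodo-1,3-bis(methoxymethoxy)benzene
Product: 6 5-benzyloxy-2-iodobenzene-1,3-diol
Conditions: HCl (2 M), MeOH/THF, rt, dark
Reagents that add atoms: none
Why: Acid-catalysed methanolysis of the two MOM acetals frees the phenols while the benzyl ether is untouched; room temperature and a short reaction time are chosen because this electron-rich aryl iodide could shift or lose iodine under stronger acid.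

Step 5
Reactants: 7 2,6-dimethoxyhydroquinone
Product: 9 1-(3,6-dihydroxy-2,4-dimethoxyphenyl)ethanone, via difluoroboron chelate 8 (not isolated)
Conditions: AcOH, BF3·OEt2, 90 °C; then H2O, warm
Reagents that add atoms: acetic acid, CC(=O)O
Why: Friedel–Crafts C-acetylation ortho to the C4 hydroxyl; C3 and C5 of 7 are the only free positions and are equivalent by symmetry, and the difluoroboron chelate of the ortho-hydroxy ketone stops a second acylation and is hydrolysed on work-up.

Step 6
Reactants: 10 4-benzyloxybenzoic acid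
Product: 11 4-benzyloxybenzoyl chloride
Conditions: (COCl)2, DMF (cat.), CH2Cl2, 0 °C → rt
Reagents that add atoms: oxalyl chloride, ClC(=O)C(Cl)=O
Why: Acid chloride formation through the chloroiminium species from DMF and oxalyl chloride; the benzyl ether is inert and the by-products are gases.

Step 7
Reactants: 9 1-(3,6-dihydroxy-2,4-dimethoxyphenyl)ethanone; 11 4-benzyloxybenzoyl chloride
Product: 13 1-(4-benzyloxyphenyl)-3-(3,6-dihydroxy-2,4-dimethoxyphenyl)propane-1,3-dione, via trilithium salt 12 (not isolated)
Conditions: LiN(SiMe3)2 (4.2 equiv), THF, −78 → −10 °C; then 11 (1 equiv), −78 °C → rt; aq. HCl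
Reagents that add atoms: none
Why: Crossed Claisen acylation (the enolate form of the Baker–Venkataraman synthesis): in the polyanion the ketone enolate carbon is far more nucleophilic than the two lithium phenoxides, so one equivalent of 11 should acylate carbon and give the 1,3-diketone directly.

Step 8
Reactants: 13 1-(4-benzyloxyphenyl)-3-(3,6-dihydroxy-2,4-dimethoxyphenyl)propane-1,3-dione
Product: 14 2-(4-benzyloxyphenyl)-6-hydroxy-5,7-dimethoxy-4H-chromen-4-one
Conditions: AcOH, H2SO4 (cat.), 95 °C
Reagents that add atoms: none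
Why: Acid-catalysed cyclodehydration of an ortho-hydroxyaryl 1,3-diketone to the flavone; only the hydroxyl ortho to the acyl group can reach the distal carbonyl and close ring C, so the other hydroxyl is left as the 6-OH between the two methyl ethers, and catalytic acid in AcOH should spare the benzyl ether.

Step 9
Reactants: 14 2-(4-benzyloxyphenyl)-6-hydroxy-5,7-dimethoxy-4H-chromen-4-one; 15 4-fluorobenzaldehyde
Product: 16 4-{[2-(4-benzyloxyphenyl)-5,7-dimethoxy-4-oxo-4H-chromen-6-yl]oxy}benzaldehyde
Conditions: K2CO3, DMF, 110 °C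
Reagents that add atoms: none
Why: Nucleophilic aromatic substitution (addition–elimination): the 6-phenoxide displaces fluoride para to the formyl group; the two ortho methoxy groups slow the attack but do not block it at this temperature, and the flavone is stable to carbonate in dry DMF.

Step 10
Reactants: 16 4-{[2-(4-benzyloxyphenyl)-5,7-dimethoxy-4-oxo-4H-chromen-6-yl]oxy}benzaldehyde
Product: 18 2-(4-benzyloxyphenyl)-6-(4-ethynylphenoxy)-5,7-dimethoxy-4H-chromen-4-one, via diazoalkene 17 (not isolated)
Conditions: dimethyl (1-diazo-2-oxopropyl)phosphonate, K2CO3, MeOH/THF, 0 °C → rt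
Reagents that add atoms: Ohira–Bestmann reagent, COP(=O)(OC)C(=[N+]=[N-])C(C)=O
Why: Seyferth–Gilbert homologation in the Ohira–Bestmann form: methanolysis of the reagent gives the diazomethylphosphonate anion, Horner–Wadsworth–Emmons olefination gives the diazoalkene, and loss of N2 with 1,2-hydride shift gives the terminal alkyne under conditions the flavone and both ethers tolerate.

Step 11
Reactants: 6 5-benzyloxy-2-iodobenzene-1,3-diol; 18 2-(4-benzyloxyphenyl)-6-(4-ethynylphenoxy)-5,7-dimethoxy-4H-chromen-4-one; 19 carbon monoxide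
Product: 22 7-benzyloxy-2-(4-{[2-(4-benzyloxyphenyl)-5,7-dimethoxy-4-oxo-4H-chromen-6-yl]oxy}phenyl)-5-hydroxy-4H-chromen-4-one, via ynone 20 (not isolated), via enaminone 21 (not isolated)
Conditions: PdCl2(PPh3)2 (5 mol %), Et2NH/DMF, CO (20 bar), 110 °C, no copper salt
Reagents that add atoms: none
Why: PdCl2(PPh3)2 is reduced in the flask to zerovalent palladium, which inserts into the C–I bond of 6; CO insertion gives the aroylpalladium iodide (bond C4a′–C4′), and alkynylation by the amine-deprotonated terminus of 18 followed by reductive elimination gives ynone 20 (bond C4′–C3′). Diethylamine adds to the ynone to give enaminone 21, and an ortho hydroxyl attacks its β-carbon in an addition–elimination that expels the amine (bond O1′–C2′). The closest known reaction is the palladium-catalysed carbonylative annulation of ortho-iodophenols with terminal arylalkynes to flavones in a secondary amine, conditions under which a flavone such as unit 1 is itself stable. Ring C′ closes in the 6-endo mode (oxa-Michael addition–elimination on the enaminone), and routing the closure through the amine adduct is what holds back 5-exo closure to the aurone. No stereocenter is formed. The step needs carbonylative coupling to outrun direct alkynylation (which would lead to a benzofuran), secured by CO pressure and the absence of copper, and it needs no choice between the two hydroxyls because 6 has a mirror plane through C2 and C5, so either closes to the same product and the other remains as the hydrogen-bonded 5′-OH.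

Step 12
Reactants: 22 7-benzyloxy-2-(4-{[2-(4-benzyloxyphenyl)-5,7-dimethoxy-4-oxo-4H-chromen-6-yl]oxy}phenyl)-5-hydroxy-4H-chromen-4-one
Product: 23 isocryptomerin, 6-[4-(5,7-dihydroxy-4-oxo-4H-chromen-2-yl)phenoxy]-5-hydroxy-2-(4-hydroxyphenyl)-7-methoxy-4H-chromen-4-one
Conditions: BCl3 (excess), pentamethylbenzene, CH2Cl2, −78 °C → rt; MeOH, then H2O
Reagents that add atoms: none
Why: Lewis-acid ether cleavage: BCl3 removes both aryl benzyl ethers at low temperature while pentamethylbenzene traps the benzyl cation so that ring A′ is not C-benzylated, and on warming it cleaves only the 5-methyl ether, which is activated through a six-membered boron chelate with the C4 carbonyl, while the unchelated 7-methyl ether and the diaryl ether stay.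

**Compound list**

1 | phloroglucinol | Oc1cc(O)cc(O)c1 | starting material
2 | 5-benzyloxybenzene-1,3-diol | Oc1cc(O)cc(OCc2ccccc2)c1 | intermediate
3 | 1-benzyloxy-3,5-bis(methoxymethoxy)benzene | COCOc1cc(OCOC)cc(OCc2ccccc2)c1 | intermediate
4 | [4-benzyloxy-2,6-bis(methoxymethoxy)phenyl]lithium (not isolated) | [Li]c1c(OCOC)cc(OCc2ccccc2)cc1OCOC | intermediate
5 | 5-benzyloxy-2-iodo-1,3-bis(methoxymethoxy)benzene | COCOc1cc(OCc2ccccc2)cc(OCOC)c1I | intermediate
6 | 5-benzyloxy-2-iodobenzene-1,3-diol | Oc1cc(OCc2ccccc2)cc(O)c1I | intermediate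
7 | 2,6-dimethoxyhydroquinone | COc1cc(O)cc(OC)c1O | starting material
8 | difluoroboron chelate of 9 (not isolated) | CC1=[O+][B-](F)(F)Oc2cc(OC)c(O)c(OC)c21 | intermediate
9 | 1-(3,6-dihydroxy-2,4-dimethoxyphenyl)ethanone | CC(=O)c1c(O)cc(OC)c(O)c1OC | intermediate
10 | 4-benzyloxybenzoic acid | OC(=O)c1ccc(OCc2ccccc2)cc1 | starting material
11 | 4-benzyloxybenzoyl chloride | ClC(=O)c1ccc(OCc2ccccc2)cc1 | intermediate
12 | trilithium enolate bis-phenoxide of 9 (not isolated) | [Li+].[Li+].[Li+].C=C([O-])c1c([O-])cc(OC)c([O-])c1OC | intermediate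
13 | 1-(4-benzyloxyphenyl)-3-(3,6-dihydroxy-2,4-dimethoxyphenyl)propane-1,3-dione | COc1cc(O)c(C(=O)CC(=O)c2ccc(OCc3ccccc3)cc2)c(OC)c1O | intermediate
14 | 2-(4-benzyloxyphenyl)-6-hydroxy-5,7-dimethoxy-4H-chromen-4-one | COc1cc2oc(-c3ccc(OCc4ccccc4)cc3)cc(=O)c2c(OC)c1O | intermediate
15 | 4-fluorobenzaldehyde | O=Cc1ccc(F)cc1 | starting material
16 | 4-{[2-(4-benzyloxyphenyl)-5,7-dimethoxy-4-oxo-4H-chromen-6-yl]oxy}benzaldehyde | COc1cc2oc(-c3ccc(OCc4ccccc4)cc3)cc(=O)c2c(OC)c1Oc1ccc(C=O)cc1 | intermediate
17 | 2-(4-benzyloxyphenyl)-6-[4-(2-diazoethenyl)phenoxy]-5,7-dimethoxy-4H-chromen-4-one (not isolated) | COc1cc2oc(-c3ccc(OCc4ccccc4)cc3)cc(=O)c2c(OC)c1Oc1ccc(C=C=[N+]=[N-])cc1 | intermediate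
18 | 2-(4-benzyloxyphenyl)-6-(4-ethynylphenoxy)-5,7-dimethoxy-4H-chromen-4-one | COc1cc2oc(-c3ccc(OCc4ccccc4)cc3)cc(=O)c2c(OC)c1Oc1ccc(C#C)cc1 | intermediate
19 | carbon monoxide | [C-]#[O+] | starting material
20 | 2-(4-benzyloxyphenyl)-6-{4-[3-(4-benzyloxy-2,6-dihydroxyphenyl)-3-oxoprop-1-ynyl]phenoxy}-5,7-dimethoxy-4H-chromen-4-one (not isolated) | COc1cc2oc(-c3ccc(OCc4ccccc4)cc3)cc(=O)c2c(OC)c1Oc1ccc(cc1)C#CC(=O)c1c(O)cc(OCc2ccccc2)cc1O | intermediate
21 | 2-(4-benzyloxyphenyl)-6-{4-[(E)-3-(4-benzyloxy-2,6-dihydroxyphenyl)-1-(diethylamino)-3-oxoprop-1-enyl]phenoxy}-5,7-dimethoxy-4H-chromen-4-one (not isolated) | COc1cc2oc(-c3ccc(OCc4ccccc4)cc3)cc(=O)c2c(OC)c1Oc1ccc(cc1)/C(N(CC)CC)=C\C(=O)c1c(O)cc(OCc2ccccc2)cc1O | intermediate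
22 | 7-benzyloxy-2-(4-{[2-(4-benzyloxyphenyl)-5,7-dimethoxy-4-oxo-4H-chromen-6-yl]oxy}phenyl)-5-hydroxy-4H-chromen-4-one | COc1cc2oc(-c3ccc(OCc4ccccc4)cc3)cc(=O)c2c(OC)c1Oc1ccc(cc1)-c1cc(=O)c2c(O)cc(OCc3ccccc3)cc2o1 | intermediate
23 | isocryptomerin | COc1cc2oc(-c3ccc(O)cc3)cc(=O)c2c(O)c1Oc1ccc(-c2cc(=O)c3c(O)cc(O)cc3o2)cc1 | target

**Step count**

Total: 12 steps. Longest linear sequence: 7 steps (7 → 9 → 13 → 14 → 16 → 18 → 22 → 23, steps 5, 7, 8, 9, 10, 11, 12).

**Steps most likely to fail**

1. Step 11. Oxidative addition of zerovalent palladium into the electron-rich, doubly ortho-oxygenated C–I bond may be slow, so that reductive loss of iodine, direct alkynylation without CO uptake (then closure to a benzofuran) or 5-exo closure to an aurone compete. The fallback builds ring C′ by the enolate acylation and cyclodehydration already used for ring C. It sets out from aldehyde 16 and comes back at 22.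
   - Pinnick oxidation (NaClO2, NaH2PO4, 2-methyl-2-butene, t-BuOH/THF/H2O) would give 4-{[2-(4-benzyloxyphenyl)-5,7-dimethoxy-4-oxo-4H-chromen-6-yl]oxy}benzoic acid F1.
   - (COCl)2 with catalytic DMF would give the corresponding benzoyl chloride F2.
   - Commercial 2,4,6-trihydroxyacetophenone would be benzylated at its one hydroxyl that is not ortho to the acetyl group (BnBr, K2CO3, acetone) to 1-(4-benzyloxy-2,6-dihydroxyphenyl)ethanone F3.
   - F3 and F2 would be joined with LiN(SiMe3)2 (4.2 equiv, THF, −78 °C → rt) to 1-(4-benzyloxy-2,6-dihydroxyphenyl)-3-(4-{[2-(4-benzyloxyphenyl)-5,7-dimethoxy-4-oxo-4H-chromen-6-yl]oxy}phenyl)propane-1,3-dione F4.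
   - AcOH with catalytic H2SO4 at 95 °C would close ring C′ through either of the two equivalent hydroxyls and give 22, which then enters step 12.

2. Step 12. The chelated 5-methyl ether may be cleaved incompletely after the benzyl ethers are gone, the 7-methyl ether may be lost on forcing, and benzyl cation equivalents may alkylate the phloroglucinol ring A′. The fallback splits the deprotection into two steps with different mechanisms. It sets out from 22 and comes back at 23.
   - Hydrogenolysis (H2, Pd/C, THF/MeOH, rt) would remove both benzyl groups without any cation and give 5-O-methylisocryptomerin F5.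
   - AlCl3 in MeCN at 60 °C would then cleave only the methyl ether peri to the C4 carbonyl through its six-membered aluminium chelate and give 23.

3. Step 4. Ipso protonation of the very electron-rich ring during the acidic acetal cleavage may cause migration or loss of iodine. The fallback avoids both the acetals and the acid. It sets out from 2 and comes back at 6.
   - Direct iodination of 2 with I2 and NaHCO3 in THF/H2O at 0 °C, the conditions that take resorcinol to 2-iodoresorcinol, should place iodine between the two hydroxyls.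
   - Any isomer iodinated next to the benzyl ether would be removed by chromatography.
   - No new compound arises.

Further compounds
F1 | step 11 | 4-{[2-(4-benzyloxyphenyl)-5,7-dimethoxy-4-oxo-4H-chromen-6-yl]oxy}benzoic acid | COc1cc2oc(-c3ccc(OCc4ccccc4)cc3)cc(=O)c2c(OC)c1Oc1ccc(C(=O)O)cc1
F2 | step 11 | 4-{[2-(4-benzyloxyphenyl)-5,7-dimethoxy-4-oxo-4H-chromen-6-yl]oxy}benzoyl chloride | COc1cc2oc(-c3ccc(OCc4ccccc4)cc3)cc(=O)c2c(OC)c1Oc1ccc(C(=O)Cl)cc1
F3 | step 11 | 1-(4-benzyloxy-2,6-dihydroxyphenyl)ethanone | CC(=O)c1c(O)cc(OCc2ccccc2)cc1O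
F4 | step 11 | 1-(4-benzyloxy-2,6-dihydroxyphenyl)-3-(4-{[2-(4-benzyloxyphenyl)-5,7-dimethoxy-4-oxo-4H-chromen-6-yl]oxy}phenyl)propane-1,3-dione | COc1cc2oc(-c3ccc(OCc4ccccc4)cc3)cc(=O)c2c(OC)c1Oc1ccc(cc1)C(=O)CC(=O)c1c(O)cc(OCc2ccccc2)cc1O
F5 | step 12 | 5-O-methylisocryptomerin | COc1cc2oc(-c3ccc(O)cc3)cc(=O)c2c(OC)c1Oc1ccc(cc1)-c1cc(=O)c2c(O)cc(O)cc2o1
F0 | step 4 | none | none
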